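**Retrosynthetic overview**
- Target 25 is a macrocyclic bis(bibenzyl) with ring A (catechol, aryloxy meta to its CH2), ring B (para-phenylene), ring C (catechol, aryloxy ortho to its CH2) and ring D (ortho-phenylene). The last operations are BBr3 cleavage of four methyl ethers (24) and an intramolecular Ullmann etherification between the ring A hydroxyl and the ring B bromide (23).
- The strategy rests on ring A: it carries three contiguous oxygens at C1, C2 and C3 and the CH2CH2 chain at C5, and only the outer O1 is the ether to ring B. Ring A is therefore built so that O1 is the only free hydroxyl.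
- Ring A is made by Stille coupling of the squarate-derived chloride 19 with the 2-stannyl-1-alkene 15, followed by 4π opening and 6π closure. This forms the C4–C5 bond and the C1–C6 bond and gives phenol 23 with O2 and O3 as methyl ethers.
- Stannane 15 comes from terminal alkyne 13 by Markovnikov stannylcupration, 13 from benzylic bromide 9 and 1-(trimethylsilyl)propyne, and 9 from aldehyde 7 (SNAr of phenol 5 with 2-fluorobenzaldehyde; 5 by Wittig olefination and diimide reduction).
- Ring order: rings B, C and D are bought as arenes, ring A is formed in step 11, and the macrocycle is closed in step 12.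

Key step: step 11

Assumption: the alkenyltin partner is carried as the trimethylstannane, because a 1,1-disubstituted alkenyl group transfers faster from the smaller tin and the Markovnikov Sn–Cu addition to 1-alkynes is best established for Me3Sn; compounds 1, 2, 6, 10 and 16 are taken as commercial.

**Step 1**
Reactants: 1 2-hydroxy-3,4-dimethoxybenzaldehyde; 2 (4-bromobenzyl)triphenylphosphonium bromide
Product: 4 6-[2-(4-bromophenyl)ethenyl]-2,3-dimethoxyphenol (E/Z mixture), via phosphorus ylide 3 (not isolated)
Conditions: KOt-Bu (2.2 equiv), THF, 0 °C to rt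
Reagents that add atoms: none
Why: Wittig olefination, in which the semistabilised ylide 3 adds to the aldehyde of the phenoxide of 1 and the oxaphosphetane collapses to the stilbene, whose E/Z ratio does not matter because the double bond is saturated in step 2.

**Step 2**
Reactants: 4 6-[2-(4-bromophenyl)ethenyl]-2,3-dimethoxyphenol
Product: 5 6-[2-(4-bromophenyl)ethyl]-2,3-dimethoxyphenol
Conditions: TsNHNH2, NaOAc, THF/H2O, reflux
Reagents that add atoms: none
Why: Diimide reduction, in which diimide released from the sulfonyl hydrazide transfers two hydrogens to the stilbene C=C in a concerted syn addition and leaves the aryl bromide untouched.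

**Step 3**
Reactants: 5 6-[2-(4-bromophenyl)ethyl]-2,3-dimethoxyphenol; 6 2-fluorobenzaldehyde
Product: 7 2-{6-[2-(4-bromophenyl)ethyl]-2,3-dimethoxyphenoxy}benzaldehyde
Conditions: K2CO3, DMA, 140 °C
Reagents that add atoms: none
Why: Nucleophilic aromatic substitution (SNAr), in which the ortho formyl group activates the C–F bond toward the hindered phenoxide of 5 while the unactivated aryl bromide is inert.

**Step 4**
Reactants: 7 2-{6-[2-(4-bromophenyl)ethyl]-2,3-dimethoxyphenoxy}benzaldehyde
Product: 8 (2-{6-[2-(4-bromophenyl)ethyl]-2,3-dimethoxyphenoxy}phenyl)methanol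
Conditions: NaBH4, MeOH/THF, 0 °C
Reagents that add atoms: none
Why: Borohydride reduction of the aryl aldehyde to the benzylic alcohol, which does not affect the ethers or the aryl bromide.

**Step 5**
Reactants: 8 (2-{6-[2-(4-bromophenyl)ethyl]-2,3-dimethoxyphenoxy}phenyl)methanol
Product: 9 2-[2-(bromomethyl)phenoxy]-1-[2-(4-bromophenyl)ethyl]-3,4-dimethoxybenzene
Conditions: CBr4, PPh3, CH2Cl2, 0 °C
Reagents that add atoms: carbon tetrabromide, BrC(Br)(Br)Br
Why: Appel bromination converts the primary benzylic alcohol into the bromide through the alkoxyphosphonium ion under neutral conditions, so no acid is present that could alkylate the electron-rich ring C.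

**Step 6**
Reactants: 9 2-[2-(bromomethyl)phenoxy]-1-[2-(4-bromophenyl)ethyl]-3,4-dimethoxybenzene; 10 1-(trimethylsilyl)propyne
Product: 12 {4-[2-(6-(2-(4-bromophenyl)ethyl)-2,3-dimethoxyphenoxy)phenyl]but-1-yn-1-yl}trimethylsilane, via 3-lithio-1-(trimethylsilyl)propyne 11 (not isolated)
Conditions: 10 (1.3 equiv), n-BuLi (1.2 equiv), THF, −78 °C; then 9, −78 to 0 °C
Reagents that add atoms: none
Why: SN2 alkylation of the silyl-stabilised propargylic carbanion by the benzylic bromide, in which the silyl group steers attack to the CH2 terminus and all n-BuLi is consumed before 9 is added, so that no bromine–lithium exchange occurs on ring B.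

**Step 7**
Reactants: 12 {4-[2-(6-(2-(4-bromophenyl)ethyl)-2,3-dimethoxyphenoxy)phenyl]but-1-yn-1-yl}trimethylsilane
Product: 13 1-[2-(4-bromophenyl)ethyl]-2-[2-(but-3-yn-1-yl)phenoxy]-3,4-dimethoxybenzene
Conditions: K2CO3 (cat.), MeOH/THF, rt
Reagents that add atoms: none
Why: Protodesilylation, in which methoxide cleaves the alkynyl C–Si bond and methanol protonates the acetylide to give the terminal alkyne.

**Step 8**
Reactants: 13 1-[2-(4-bromophenyl)ethyl]-2-[2-(but-3-yn-1-yl)phenoxy]-3,4-dimethoxybenzene
Product: 15 {4-[2-(6-(2-(4-bromophenyl)ethyl)-2,3-dimethoxyphenoxy)phenyl]but-1-en-2-yl}trimethylstannane, via alkenylcopper adduct 14 (not isolated)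
Conditions: (Me3Sn)2, MeLi, THF, −20 °C; CuBr·SMe2, −78 °C; then 13, MeOH (excess), −63 °C
Reagents that add atoms: hexamethylditin, C[Sn](C)(C)[Sn](C)(C)C
Why: Stannylcupration, in which Me3SnCu·SMe2 adds syn across the terminal alkyne with tin on the internal carbon and the alkenylcopper 14 is protonated in situ by methanol, the established route from 1-alkynes to 2-trimethylstannyl-1-alkenes, at a temperature where the aryl bromide is not attacked.

**Step 9**
Reactants: 16 dimethyl squarate
Product: 17 4-hydroxy-2,3-dimethoxycyclobut-2-en-1-one (racemic)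
Conditions: LiAlH(O-t-Bu)3 (1.05 equiv), THF, −78 °C; aqueous KNaC4H4O6 work-up
Reagents that add atoms: none
Why: Selective 1,2-monoreduction of one squarate carbonyl by the bulky hydride, in which the aluminium alkoxide formed shields the second carbonyl and the buffered work-up avoids acid-promoted loss of methanol.

**Step 10**
Reactants: 17 4-hydroxy-2,3-dimethoxycyclobut-2-en-1-one
Product: 19 4-chloro-2,3-dimethoxycyclobut-2-en-1-one (racemic), via chlorosulfite ester 18 (not isolated)
Conditions: SOCl2, pyridine, CH2Cl2, −20 to 0 °C; used crude at once under argon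
Reagents that add atoms: thionyl chloride, ClS(Cl)=O
Why: Deoxychlorination through the chlorosulfite, which ionises readily to the methoxy-stabilised oxocyclobutenyl cation and collapses with chloride at C4 to restore the conjugated vinylogous ester; the chloride is moisture-sensitive and is therefore not purified.

**Step 11**
Reactants: 19 4-chloro-2,3-dimethoxycyclobut-2-en-1-one (1.3 equiv); 15 {4-[2-(6-(2-(4-bromophenyl)ethyl)-2,3-dimethoxyphenoxy)phenyl]but-1-en-2-yl}trimethylstannane
Product: 23 5-[2-(2-{6-[2-(4-bromophenyl)ethyl]-2,3-dimethoxyphenoxy}phenyl)ethyl]-2,3-dimethoxyphenol, via 4-alkenylcyclobutenone 20 (not isolated), via dienylketene 21 (not isolated), via cyclohexa-2,4-dienone 22 (not isolated)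
Conditions: Pd2(dba)3 (2.5 mol %), tri(2-furyl)phosphine (10 mol %), dioxane, 50 °C; then 100 °C
Reagents that add atoms: none
Why: Zerovalent palladium inserts into the C4–Cl bond of 19, which is allylic and alpha to the carbonyl, the alkenyl group of 15 is transferred from tin, and reductive elimination at the unsubstituted ring carbon gives 20, as in the known Stille coupling of 4-chlorocyclobutenones with alkenylstannanes. On heating, 20 opens reversibly by conrotatory 4π electrocyclic cleavage of the C1–C4 bond to the dienylketene 21; the isomer with the alkenyl group rotated inward then closes ring A by disrotatory 6π electrocyclisation between the ketene carbon and the terminal CH2, giving the 6-membered dienone 22, which enolises to phenol 23. The closest known reaction type is the thermal rearrangement of 4-alkenyl- and 4-arylcyclobutenones to phenols. No stereocentre is set, and the racemic centre of 19 and 20 is lost on ring opening. Chemoselectivity for the C–Cl bond over the ring B aryl bromide rests on the much faster oxidative addition of the activated chloride with the weakly donating furylphosphine at 50 °C, and the stannane is the limiting partner so that none remains when the temperature is raised. Regiochemistry follows from connectivity: the tin-bearing carbon becomes the chain-bearing C5, the squarate methoxy groups end at C2 and C3, and the ketene oxygen becomes the only free hydroxyl at C1, provided that coupling occurs at the CH terminus of the oxocyclobutenyl unit, which is the less hindered end and restores the vinylogous ester.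

**Step 12**
Reactants: 23 5-[2-(2-{6-[2-(4-bromophenyl)ethyl]-2,3-dimethoxyphenoxy}phenyl)ethyl]-2,3-dimethoxyphenol
Product: 24 macrocyclic tetramethyl ether (ring A O1 bonded to the para carbon of ring B; methoxy groups at C2 and C3 of ring A and at C3 and C4 of ring C)
Conditions: CuI (20 mol %), N,N-dimethylglycine·HCl (60 mol %), Cs2CO3, dioxane, 100 °C, slow addition to 2 mM
Reagents that add atoms: none
Why: Intramolecular Ullmann diaryl ether synthesis, in which the copper phenoxide of ring A couples with the ring B bromide and high dilution favours ring closure over oligomerisation.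

**Step 13**
Reactants: 24 macrocyclic tetramethyl ether
Product: 25 target macrocycle CNP0114693.0 (achiral tetraphenol)
Conditions: BBr3 (excess), CH2Cl2, −78 °C to rt; then H2O
Reagents that add atoms: none
Why: Lewis acid cleavage of aryl methyl ethers, in which BBr3 coordinates each methoxy oxygen and bromide removes the methyl group, whereas the two diaryl ether bonds offer no sp3 carbon for attack and survive.

**Compound list**
1 | 2-hydroxy-3,4-dimethoxybenzaldehyde | COc1ccc(C=O)c(O)c1OC | starting material
2 | (4-bromobenzyl)triphenylphosphonium bromide | [Br-].Brc1ccc(C[P+](c2ccccc2)(c2ccccc2)c2ccccc2)cc1 | starting material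
3 | (4-bromobenzylidene)triphenylphosphorane | Brc1ccc(C=P(c2ccccc2)(c2ccccc2)c2ccccc2)cc1 | intermediate
4 | 6-[2-(4-bromophenyl)ethenyl]-2,3-dimethoxyphenol (E/Z mixture) | COc1ccc(C=Cc2ccc(Br)cc2)c(O)c1OC | intermediate
5 | 6-[2-(4-bromophenyl)ethyl]-2,3-dimethoxyphenol | COc1ccc(CCc2ccc(Br)cc2)c(O)c1OC | intermediate
6 | 2-fluorobenzaldehyde | O=Cc1ccccc1F | starting material
7 | 2-{6-[2-(4-bromophenyl)ethyl]-2,3-dimethoxyphenoxy}benzaldehyde | O=Cc1ccccc1Oc1c(CCc2ccc(Br)cc2)ccc(OC)c1OC | intermediate
8 | (2-{6-[2-(4-bromophenyl)ethyl]-2,3-dimethoxyphenoxy}phenyl)methanol | OCc1ccccc1Oc1c(CCc2ccc(Br)cc2)ccc(OC)c1OC | intermediate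
9 | 2-[2-(bromomethyl)phenoxy]-1-[2-(4-bromophenyl)ethyl]-3,4-dimethoxybenzene | BrCc1ccccc1Oc1c(CCc2ccc(Br)cc2)ccc(OC)c1OC | intermediate
10 | 1-(trimethylsilyl)propyne | CC#C[Si](C)(C)C | starting material
11 | 3-lithio-1-(trimethylsilyl)propyne | [Li]CC#C[Si](C)(C)C | intermediate
12 | {4-[2-(6-(2-(4-bromophenyl)ethyl)-2,3-dimethoxyphenoxy)phenyl]but-1-yn-1-yl}trimethylsilane | C[Si](C)(C)C#CCCc1ccccc1Oc1c(CCc2ccc(Br)cc2)ccc(OC)c1OC | intermediate
13 | 1-[2-(4-bromophenyl)ethyl]-2-[2-(but-3-yn-1-yl)phenoxy]-3,4-dimethoxybenzene | C#CCCc1ccccc1Oc1c(CCc2ccc(Br)cc2)ccc(OC)c1OC | intermediate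
14 | (Z)-1-cuprio-2-trimethylstannyl-1-alkene adduct of 13 (Cu and Sn cis) | [Cu]/C=C(\[Sn](C)(C)C)CCc1ccccc1Oc1c(CCc2ccc(Br)cc2)ccc(OC)c1OC | intermediate
15 | {4-[2-(6-(2-(4-bromophenyl)ethyl)-2,3-dimethoxyphenoxy)phenyl]but-1-en-2-yl}trimethylstannane | C=C(CCc1ccccc1Oc1c(CCc2ccc(Br)cc2)ccc(OC)c1OC)[Sn](C)(C)C | intermediate
16 | dimethyl squarate | COC1=C(OC)C(=O)C1=O | starting material
17 | 4-hydroxy-2,3-dimethoxycyclobut-2-en-1-one (racemic) | COC1=C(OC)C(O)C1=O | intermediate
18 | 2,3-dimethoxy-4-oxocyclobut-2-en-1-yl chlorosulfite (racemic) | COC1=C(OC)C(OS(Cl)=O)C1=O | intermediate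
19 | 4-chloro-2,3-dimethoxycyclobut-2-en-1-one (racemic) | COC1=C(OC)C(Cl)C1=O | intermediate
20 | 4-alkenyl-2,3-dimethoxycyclobut-2-en-1-one carrying rings D, C and B (racemic) | COC1=C(OC)C(C(=C)CCc2ccccc2Oc2c(CCc3ccc(Br)cc3)ccc(OC)c2OC)C1=O | intermediate
21 | (3E)-2,3-dimethoxy-5-methylidenehepta-1,3-dien-1-one (dienylketene) carrying rings D, C and B at C7 | O=C=C(OC)/C(OC)=C\C(=C)CCc1ccccc1Oc1c(CCc2ccc(Br)cc2)ccc(OC)c1OC | intermediate
22 | 5-substituted 2,3-dimethoxycyclohexa-2,4-dien-1-one (keto tautomer of 23) | O=C1CC(CCc2ccccc2Oc2c(CCc3ccc(Br)cc3)ccc(OC)c2OC)=CC(OC)=C1OC | intermediate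
23 | 5-[2-(2-{6-[2-(4-bromophenyl)ethyl]-2,3-dimethoxyphenoxy}phenyl)ethyl]-2,3-dimethoxyphenol | Oc1cc(CCc2ccccc2Oc2c(CCc3ccc(Br)cc3)ccc(OC)c2OC)cc(OC)c1OC | intermediate
24 | macrocyclic tetramethyl ether of the target | COc1cc2cc(c1OC)Oc1ccc(cc1)CCc1ccc(OC)c(OC)c1Oc1ccccc1CC2 | intermediate
25 | CNP0114693.0 (macrocyclic bis(bibenzyl) tetraphenol, achiral) | Oc1cc2cc(c1O)Oc1ccc(cc1)CCc1ccc(O)c(O)c1Oc1ccccc1CC2 | target

**Totals**
Total step count: 13. Longest linear sequence: 11 steps (steps 1 to 8, then 11, 12 and 13); steps 9 and 10 form the short squarate branch.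

**Steps most likely to fail**

Step 11. The chloride 19 may ionise and hydrolyse before oxidative addition, transfer of the hindered 1,1-disubstituted alkenyl group from tin to palladium may be slow, coupling may occur at the methoxy-bearing terminus, or palladium may insert into the aryl bromide at 100 °C. The fallback builds ring A from a bought arene instead of by benzannulation and sets out from benzylic bromide 9. PPh3 in toluene at reflux should give the benzyltriphenylphosphonium bromide F1. Wittig olefination of commercial 3-hydroxy-4,5-dimethoxybenzaldehyde with F1 (KOt-Bu, THF) should give the stilbene F2 as an E/Z mixture. Diimide reduction under the conditions of step 2 then returns to the route at 23.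

Step 12. Intermolecular etherification may outrun ring closure, or the bromide may be lost by reduction at the high temperature. The fallback replaces the copper-catalysed coupling of a halide by an oxidative coupling of a boronic acid at room temperature and sets out from 23. Miyaura borylation (bis(pinacolato)diboron, PdCl2(dppf), KOAc, dioxane, 80 °C) should give the pinacol boronate F3. Transesterification with methylboronic acid (0.1 M HCl, acetone/water) should free the boronic acid F4. Chan–Lam macrocyclisation (Cu(OAc)2, Et3N, 4 Å molecular sieves, CH2Cl2, air, rt, high dilution) comes back to the route at 24.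

Step 8. The Sn–Cu addition may proceed with the opposite regiochemistry, or the stannyl metal species may attack the aryl bromide. The fallback fixes the position of tin through a ketone and sets out from alkyne 13. Markovnikov hydration (NaAuCl4 cat., MeOH/H2O, reflux) should give the methyl ketone F5. Kinetic enolisation on the methyl side (LiN(i-Pr)2, THF, −78 °C) and trapping with PhNTf2 should give the enol triflate F6. Stannylation with (Me3Sn)2, Pd(PPh3)4 and LiCl in THF at 60 °C, where the enol triflate should undergo oxidative addition faster than the unactivated aryl bromide, returns to the route at 15.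

**Further compounds**
F1 | step 11 | {2-[6-(2-(4-bromophenyl)ethyl)-2,3-dimethoxyphenoxy]benzyl}triphenylphosphonium bromide | [Br-].COc1ccc(CCc2ccc(Br)cc2)c(Oc2ccccc2C[P+](c2ccccc2)(c2ccccc2)c2ccccc2)c1OC
F2 | step 11 | 5-[2-(2-{6-[2-(4-bromophenyl)ethyl]-2,3-dimethoxyphenoxy}phenyl)ethenyl]-2,3-dimethoxyphenol (E/Z mixture) | Oc1cc(C=Cc2ccccc2Oc2c(CCc3ccc(Br)cc3)ccc(OC)c2OC)cc(OC)c1OC
F3 | step 12 | pinacol boronate of 23 (Bpin in place of Br on ring B) | Oc1cc(CCc2ccccc2Oc2c(CCc3ccc(cc3)B3OC(C)(C)C(C)(C)O3)ccc(OC)c2OC)cc(OC)c1OC
F4 | step 12 | boronic acid of 23 (B(OH)2 in place of Br on ring B) | Oc1cc(CCc2ccccc2Oc2c(CCc3ccc(cc3)B(O)O)ccc(OC)c2OC)cc(OC)c1OC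
F5 | step 8 | 4-(2-{6-[2-(4-bromophenyl)ethyl]-2,3-dimethoxyphenoxy}phenyl)butan-2-one | CC(=O)CCc1ccccc1Oc1c(CCc2ccc(Br)cc2)ccc(OC)c1OC
F6 | step 8 | 4-(2-{6-[2-(4-bromophenyl)ethyl]-2,3-dimethoxyphenoxy}phenyl)but-1-en-2-yl trifluoromethanesulfonate | C=C(CCc1ccccc1Oc1c(CCc2ccc(Br)cc2)ccc(OC)c1OC)OS(=O)(=O)C(F)(F)F
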